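**Plan**

1. Numbering is that of the target decalin: ring B = C-1 to C-4, C-4a, C-8a (C-2 acrylic acid, C-4 ester oxygen, C-4a methyl); ring A = C-4a, C-5 to C-8, C-8a (C-8 tertiary carbinol); β is the face of the C-4a methyl group.
2. Retrosynthesis: the acid goes back to the isopropenyl methyl group and the ester to the C-4 alcohol; ring A is then opened at C-6–C-7 and C-8–C-8a in one stroke, which takes out C-7/C-8 with its methyl as an isopropenyl group on boron; C-4a–C-5 (enolate alkylation) and C-8a–B (conjugate borylation) lead back to (R)-carvone.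
3. Enabling feature: C-8 is a methyl-bearing tertiary carbinol between the ring CH2 C-7 and the ring-fusion CH C-8a. A B-isopropenyl boronate on C-8a is this unit in masked form: its CH2 end takes the C-6 radical, the 1,2-shift of C-8a from boron to C-8 closes ring A, and the boron left on C-8 becomes the hydroxyl.
4. Forward: ring B is the carvone ring (carvone C=O becomes C-4, its methyl-bearing carbon C-4a, its enone β-carbon C-8a, its isopropenyl carbon C-2); borylation, quaternisation and reduction follow, then ring A is made by the boron-mediated annulation, then esterification and side-chain oxidation.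
5. Stereochemistry: C-2 from (R)-carvone; C-8a by conjugate borylation anti to isopropenyl; C-4a by alkylation anti to boron; C-4 by equatorial hydride delivery; C-8a/C-8 in the key step by retentive 1,2-migration with equatorial expulsion of boron; the acyl stereocentre from (3R)-3-methylpentanoic acid.

Key step: step 6

Remark: (3R)-3-methylpentanoic acid and 2-bromoethyl trifluoromethanesulfonate are taken as catalogue chemicals; Bpin = 4,4,5,5-tetramethyl-1,3,2-dioxaborolan-2-yl.

**Route**

Step 1
Reactants: 1 (R)-(−)-carvone; 2 bis(pinacolato)diboron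
Product: 3 (3R,5R)-2-methyl-5-(prop-1-en-2-yl)-3-(Bpin)cyclohexan-1-one (both C-2 epimers)
Conditions: CuCl (5 mol %), DPEphos (5 mol %), NaOt-Bu (10 mol %), MeOH (2 equiv), THF, rt
Reagents that add atoms: bis(pinacolato)diboron (2), CC1(C)OB(OC1(C)C)B1OC(C)(C)C(C)(C)O1
Why: Copper-catalysed conjugate borylation of the enone, in which the boryl-copper species should add to the β-carbon by axial attack anti to the isopropenyl group, so that the C–B centre (future C-8a) is set trans to isopropenyl; the epimeric α-centre is erased in step 2.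

Step 2
Reactants: 3 β-boryl ketone; 4 2-bromoethyl trifluoromethanesulfonate
Product: 5 (2S,3R,5R)-2-(2-bromoethyl)-2-methyl-5-(prop-1-en-2-yl)-3-(Bpin)cyclohexan-1-one
Conditions: LiN(SiMe3)2 (0.98 equiv), THF, −78 to 0 °C; then 4, −78 °C to rt
Reagents that add atoms: 2-bromoethyl trifluoromethanesulfonate (4), BrCCOS(=O)(=O)C(F)(F)F
Why: Enolate C-alkylation: equilibration should give the more substituted lithium enolate (fully substituted, further held by an O→B enoxyborate-type chelate), which displaces the triflate in preference to the bromide from the face anti to the Bpin group and cis to the isopropenyl group (axial attack through a chair-like transition state), setting the quaternary centre (future C-4a).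

Step 3
Reactants: 5 bromo ketone
Product: 6 (1S,2S,3R,5R)-2-(2-bromoethyl)-2-methyl-5-(prop-1-en-2-yl)-3-(Bpin)cyclohexan-1-ol
Conditions: LiBH(s-Bu)3 (L-Selectride), THF, −78 °C; AcOH quench at −78 °C
Reagents that add atoms: none
Why: Diastereoselective ketone reduction with a bulky trialkylborohydride: in the favoured chair (isopropenyl equatorial, Bpin and the bromoethyl arm axial) the axial trajectory is blocked by the 1,3-diaxial Bpin group, so hydride should enter equatorially and give the alcohol cis to boron (future C-4, β-oxygen); the cold quench keeps the bromo alkoxide from closing to a tetrahydrofuran.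

Step 4
Reactants: 6 bromo alcohol
Product: 7 {[(1S,2S,3R,5R)-2-(2-bromoethyl)-2-methyl-5-(prop-1-en-2-yl)-3-(Bpin)cyclohexyl]oxy}triethylsilane
Conditions: Et3SiOTf, 2,6-lutidine, CH2Cl2, −78 °C
Reagents that add atoms: triethylsilyl trifluoromethanesulfonate, CC[Si](CC)(CC)OS(=O)(=O)C(F)(F)F
Why: Silyl ether formation with the silyl triflate, needed for the hindered axial alcohol; the ether protects the hydroxyl against the organolithium of step 6 and prevents alkoxide–boron chelation.

Step 5
Reactants: 7 bromide
Product: 8 {[(1S,2S,3R,5R)-2-(2-iodoethyl)-2-methyl-5-(prop-1-en-2-yl)-3-(Bpin)cyclohexyl]oxy}triethylsilane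
Conditions: NaI, acetone, reflux
Reagents that add atoms: sodium iodide, [Na+].[I-]
Why: Finkelstein halide exchange (SN2 at the primary carbon) gives the iodide that single-electron reduction requires; no stereocentre is touched.

Step 6
Reactants: 8 iodide; 9 2-bromopropene
Product: 12 (1R,4aS,5S,7R,8aR)-1,4a-dimethyl-7-(prop-1-en-2-yl)-5-[(triethylsilyl)oxy]decahydronaphthalen-1-ol, via lithium boronate complex 10 (not isolated), via tertiary boronic ester 11 (not isolated)
Conditions: 9, t-BuLi (2 equiv), Et2O, −78 °C; add 8, THF, −78 °C; then fac-Ir(ppy)3 (1 mol %), MeCN, blue LEDs, rt; then NaOH, H2O2, 0 °C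
Reagents that add atoms: isopropenyllithium, [Li]C(C)=C (made in the flask from 2-bromopropene (9), CC(Br)=C); hydrogen peroxide, OO
Why: Proposed new method: isopropenyllithium adds to the boron of 8 to give boronate complex 10; photoexcited fac-Ir(ppy)3 reduces the C–I bond, the primary C-6 radical adds to the CH2 terminus (future C-7) of the electron-rich B-isopropenyl group, the tertiary α-boryl radical is oxidised by the tetravalent iridium formed in the first electron transfer (or passes the chain on by iodine-atom abstraction), and the resulting cation is quenched by 1,2-migration of C-8a from boron to C-8, after which basic peroxide replaces boron by hydroxyl with retention. The closest known reaction type is the intermolecular radical–polar crossover (conjunctive) three-component coupling of alkenylboronate complexes with alkyl iodides, here made intramolecular with an unactivated primary iodide so that it becomes a ring-forming annulation. Ring A is closed by a 7-endo-trig radical cyclisation to a seven-membered boracycle, which contracts to the cyclohexane when the 1,2-shift excises the boron atom from the ring. C-8a is controlled by the C–B stereocentre made in step 1, because the migrating carbon keeps its configuration, and this gives the trans ring fusion that closure onto an sp2 ring-fusion carbon could not give; C-8 is controlled by the tether, since C-8 has to enter between boron and C-4a, so boron is pushed out anti to C-4a into the equatorial site, methyl ends axial and the oxidation then gives the equatorial (α) hydroxyl. The step needs 7-endo attack to win over 6-exo attack at the boron-bearing carbon, over 1,5-hydrogen transfer and over attack on the remote isopropenyl group: the terminal carbon is the unhindered one and leads to the stabilised tertiary radical, the two arms are gauche (diequatorial) in the chair that the bulky borate prefers, and no hydrogen-atom donor is present.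

Step 7
Reactants: 12 silyl ether
Product: 13 (1S,3R,4aR,5R,8aS)-5,8a-dimethyl-3-(prop-1-en-2-yl)decahydronaphthalene-1,5-diol
Conditions: HF·pyridine, pyridine, THF, 0 °C to rt
Reagents that add atoms: none
Why: Fluoride-driven desilylation (Si–F bond formation); the buffered reagent should leave the tertiary alcohol and the isopropenyl group untouched.

Step 8
Reactants: 13 diol; 14 (3R)-3-methylpentanoic acid
Product: 15 (1S,3R,4aR,5R,8aS)-5-hydroxy-5,8a-dimethyl-3-(prop-1-en-2-yl)decahydronaphthalen-1-yl (3R)-3-methylpentanoate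
Conditions: DCC, DMAP (0.5 equiv), CH2Cl2, 0 °C to rt
Reagents that add atoms: (3R)-3-methylpentanoic acid (14), CC[C@@H](C)CC(=O)O
Why: Steglich esterification (carbodiimide activation, acyl transfer by DMAP): only the secondary equatorial hydroxyl should be acylated, the tertiary hydroxyl being inert, and the β-stereocentre of the acid cannot epimerise.

Step 9
Reactants: 15 ester
Product: 16 (1S,3R,4aR,5R,8aS)-5-hydroxy-3-(3-hydroxyprop-1-en-2-yl)-5,8a-dimethyldecahydronaphthalen-1-yl (3R)-3-methylpentanoate
Conditions: SeO2 (0.3 equiv), t-BuOOH, CH2Cl2, rt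
Reagents that add atoms: selenium dioxide, O=[Se]=O (catalytic oxygen carrier); tert-butyl hydroperoxide, CC(C)(C)OO (terminal oxidant)
Why: Selenium dioxide allylic oxidation (ene reaction, then [2,3]-sigmatropic shift) should convert the isopropenyl methyl group into the primary allylic alcohol; any enal formed alongside is carried on, since step 10 converges both.

Step 10
Reactants: 16 allylic alcohol
Product: 18 2-[(2R,4S,4aS,8R,8aR)-8-hydroxy-4a,8-dimethyl-4-{[(3R)-3-methylpentanoyl]oxy}decahydronaphthalen-2-yl]prop-2-enoic acid, via enal 17 (not isolated)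
Conditions: TEMPO (cat.), NaOCl (cat.), NaClO2, MeCN/phosphate buffer (pH 6.7), 35 °C
Reagents that add atoms: sodium chlorite, [Na+].[O-]Cl=O
Why: Oxoammonium (TEMPO) oxidation to the enal, followed in the same flask by chlorite (Pinnick-type) oxidation, should give the acrylic acid; hypochlorite is kept catalytic so the alkene is not chlorinated, and the ester, the tertiary alcohol and all stereocentres are left alone.

**Compound list**

1 | (R)-(−)-carvone, (5R)-2-methyl-5-(prop-1-en-2-yl)cyclohex-2-en-1-one | CC1=CC[C@H](CC1=O)C(C)=C | starting material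
2 | bis(pinacolato)diboron | CC1(C)OB(OC1(C)C)B1OC(C)(C)C(C)(C)O1 | starting material
3 | (3R,5R)-2-methyl-5-(prop-1-en-2-yl)-3-(Bpin)cyclohexan-1-one, Bpin trans to isopropenyl, both C-2 epimers | C=C(C)[C@H]1CC(=O)C(C)[C@H](B2OC(C)(C)C(C)(C)O2)C1 | intermediate
4 | 2-bromoethyl trifluoromethanesulfonate | BrCCOS(=O)(=O)C(F)(F)F | starting material
5 | (2S,3R,5R)-2-(2-bromoethyl)-2-methyl-5-(prop-1-en-2-yl)-3-(Bpin)cyclohexan-1-one | C=C(C)[C@H]1CC(=O)[C@@](C)(CCBr)[C@H](B2OC(C)(C)C(C)(C)O2)C1 | intermediate
6 | (1S,2S,3R,5R)-2-(2-bromoethyl)-2-methyl-5-(prop-1-en-2-yl)-3-(Bpin)cyclohexan-1-ol | C=C(C)[C@H]1C[C@H](O)[C@@](C)(CCBr)[C@H](B2OC(C)(C)C(C)(C)O2)C1 | intermediate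
7 | {[(1S,2S,3R,5R)-2-(2-bromoethyl)-2-methyl-5-(prop-1-en-2-yl)-3-(Bpin)cyclohexyl]oxy}triethylsilane | C=C(C)[C@H]1C[C@H](O[Si](CC)(CC)CC)[C@@](C)(CCBr)[C@H](B2OC(C)(C)C(C)(C)O2)C1 | intermediate
8 | {[(1S,2S,3R,5R)-2-(2-iodoethyl)-2-methyl-5-(prop-1-en-2-yl)-3-(Bpin)cyclohexyl]oxy}triethylsilane | C=C(C)[C@H]1C[C@H](O[Si](CC)(CC)CC)[C@@](C)(CCI)[C@H](B2OC(C)(C)C(C)(C)O2)C1 | intermediate
9 | 2-bromopropene | CC(Br)=C | starting material
10 | lithium boronate complex of 8 (boron tetracoordinate: pinacolato, isopropenyl and the ring carbon; all centres as in 8; formed in the flask) | [Li+].C=C(C)[C@H]1C[C@H](O[Si](CC)(CC)CC)[C@@](C)(CCI)[C@H]([B-]2(C(C)=C)OC(C)(C)C(C)(C)O2)C1 | intermediate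
11 | triethyl{[(1S,3R,4aS,5S,8aS)-5,8a-dimethyl-3-(prop-1-en-2-yl)-5-(Bpin)decahydronaphthalen-1-yl]oxy}silane (trans-decalin, Bpin equatorial, formed in the flask) | C=C(C)[C@H]1C[C@H](O[Si](CC)(CC)CC)[C@@]2(C)CCC[C@@](C)(B3OC(C)(C)C(C)(C)O3)[C@@H]2C1 | intermediate
12 | (1R,4aS,5S,7R,8aR)-1,4a-dimethyl-7-(prop-1-en-2-yl)-5-[(triethylsilyl)oxy]decahydronaphthalen-1-ol | C=C(C)[C@H]1C[C@H](O[Si](CC)(CC)CC)[C@@]2(C)CCC[C@@](C)(O)[C@@H]2C1 | intermediate
13 | (1S,3R,4aR,5R,8aS)-5,8a-dimethyl-3-(prop-1-en-2-yl)decahydronaphthalene-1,5-diol | C=C(C)[C@H]1C[C@H](O)[C@@]2(C)CCC[C@@](C)(O)[C@@H]2C1 | intermediate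
14 | (3R)-3-methylpentanoic acid | CC[C@@H](C)CC(=O)O | starting material
15 | (1S,3R,4aR,5R,8aS)-5-hydroxy-5,8a-dimethyl-3-(prop-1-en-2-yl)decahydronaphthalen-1-yl (3R)-3-methylpentanoate | C=C(C)[C@H]1C[C@H](OC(=O)C[C@H](C)CC)[C@@]2(C)CCC[C@@](C)(O)[C@@H]2C1 | intermediate
16 | (1S,3R,4aR,5R,8aS)-5-hydroxy-3-(3-hydroxyprop-1-en-2-yl)-5,8a-dimethyldecahydronaphthalen-1-yl (3R)-3-methylpentanoate | C=C(CO)[C@H]1C[C@H](OC(=O)C[C@H](C)CC)[C@@]2(C)CCC[C@@](C)(O)[C@@H]2C1 | intermediate
17 | (1S,3R,4aR,5R,8aS)-5-hydroxy-5,8a-dimethyl-3-(3-oxoprop-1-en-2-yl)decahydronaphthalen-1-yl (3R)-3-methylpentanoate (formed in the flask) | C=C(C=O)[C@H]1C[C@H](OC(=O)C[C@H](C)CC)[C@@]2(C)CCC[C@@](C)(O)[C@@H]2C1 | intermediate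
18 | 2-[(2R,4S,4aS,8R,8aR)-8-hydroxy-4a,8-dimethyl-4-{[(3R)-3-methylpentanoyl]oxy}decahydronaphthalen-2-yl]prop-2-enoic acid | C=C(C(=O)O)[C@H]1C[C@H](OC(=O)C[C@H](C)CC)[C@@]2(C)CCC[C@@](C)(O)[C@@H]2C1 | target

**Step count and risks**

Total steps: 10. Longest linear sequence: 10 steps (1 to 18).

Step 6 (proposed new method). What may go wrong: the 7-endo radical addition may be too slow, so that hydrogen-atom abstraction or intramolecular hydrogen transfer takes over, and the facial control of the 1,2-shift may be incomplete. The fallback sets out from 8 and returns at 12, using known reactions. A Zweifel olefination of 8 (isopropenyllithium, THF, −78 °C; I2; NaOMe, MeOH, −78 to 0 °C) should give, with retention at the migrating carbon, triethyl{[(1S,2S,3S,5R)-2-(2-iodoethyl)-2-methyl-3,5-di(prop-1-en-2-yl)cyclohexyl]oxy}silane F1. Its iodide is then cyclised under tin hydride/oxygen conditions (Bu3SnH, BEt3, air, toluene, 0 °C; then PPh3). The C-6 radical should close 6-endo onto the CH2 terminus of the new isopropenyl group, because the 5-exo mode would need attack at the fully substituted alkene carbon and a trans-fused five-membered ring. The tertiary C-8 radical should be trapped by O2 from the equatorial face, the axial face being shielded by the C-4a methyl group, and the hydroperoxide is reduced to 12.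

Step 2. What may go wrong: O-alkylation and base-induced elimination of the hard triflate may compete with C-alkylation at the hindered, fully substituted enolate carbon. The fallback sets out from 3 and returns at 8, and builds the arm from a soft α-halo ester. The enolate of 3 (LiN(SiMe3)2, THF) is alkylated with methyl bromoacetate to methyl 2-[(1S,2R,4R)-1-methyl-6-oxo-4-(prop-1-en-2-yl)-2-(Bpin)cyclohexyl]acetate F2. Reduction with LiBH(s-Bu)3 at −78 °C gives methyl 2-[(1S,2R,4R,6S)-6-hydroxy-1-methyl-4-(prop-1-en-2-yl)-2-(Bpin)cyclohexyl]acetate F3, and silylation (Et3SiOTf, 2,6-lutidine) gives methyl 2-[(1S,2R,4R,6S)-1-methyl-4-(prop-1-en-2-yl)-2-(Bpin)-6-[(triethylsilyl)oxy]cyclohexyl]acetate F4. Reduction with i-Bu2AlH (CH2Cl2, −78 °C) gives 2-[(1S,2R,4R,6S)-1-methyl-4-(prop-1-en-2-yl)-2-(Bpin)-6-[(triethylsilyl)oxy]cyclohexyl]ethan-1-ol F5, and an Appel reaction (I2, PPh3, imidazole) gives 8.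

Step 9. What may go wrong: the ene step may attack the ring methine C–H next to the alkene instead of the methyl group, and over-oxidation may occur. The fallback sets out from 15 and returns at 17. Ene-type chlorination with hypochlorous acid (Ca(OCl)2, solid CO2, CH2Cl2/H2O, 0 °C) should give (1S,3R,4aR,5R,8aS)-3-(3-chloroprop-1-en-2-yl)-5-hydroxy-5,8a-dimethyldecahydronaphthalen-1-yl (3R)-3-methylpentanoate F6. Oxidation of the allylic chloride with N-methylmorpholine N-oxide (MeCN, rt) gives enal 17, which the chlorite stage of step 10 converts into 18.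

Further compounds
F1 | step 6 | triethyl{[(1S,2S,3S,5R)-2-(2-iodoethyl)-2-methyl-3,5-di(prop-1-en-2-yl)cyclohexyl]oxy}silane | C=C(C)[C@H]1C[C@H](O[Si](CC)(CC)CC)[C@@](C)(CCI)[C@H](C(C)=C)C1
F2 | step 2 | methyl 2-[(1S,2R,4R)-1-methyl-6-oxo-4-(prop-1-en-2-yl)-2-(Bpin)cyclohexyl]acetate | C=C(C)[C@H]1CC(=O)[C@@](C)(CC(=O)OC)[C@H](B2OC(C)(C)C(C)(C)O2)C1
F3 | step 2 | methyl 2-[(1S,2R,4R,6S)-6-hydroxy-1-methyl-4-(prop-1-en-2-yl)-2-(Bpin)cyclohexyl]acetate | C=C(C)[C@H]1C[C@H](O)[C@@](C)(CC(=O)OC)[C@H](B2OC(C)(C)C(C)(C)O2)C1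
F4 | step 2 | methyl 2-[(1S,2R,4R,6S)-1-methyl-4-(prop-1-en-2-yl)-2-(Bpin)-6-[(triethylsilyl)oxy]cyclohexyl]acetate | C=C(C)[C@H]1C[C@H](O[Si](CC)(CC)CC)[C@@](C)(CC(=O)OC)[C@H](B2OC(C)(C)C(C)(C)O2)C1
F5 | step 2 | 2-[(1S,2R,4R,6S)-1-methyl-4-(prop-1-en-2-yl)-2-(Bpin)-6-[(triethylsilyl)oxy]cyclohexyl]ethan-1-ol | C=C(C)[C@H]1C[C@H](O[Si](CC)(CC)CC)[C@@](C)(CCO)[C@H](B2OC(C)(C)C(C)(C)O2)C1
F6 | step 9 | (1S,3R,4aR,5R,8aS)-3-(3-chloroprop-1-en-2-yl)-5-hydroxy-5,8a-dimethyldecahydronaphthalen-1-yl (3R)-3-methylpentanoate | C=C(CCl)[C@H]1C[C@H](OC(=O)C[C@H](C)CC)[C@@]2(C)CCC[C@@](C)(O)[C@@H]2C1
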